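**Assumption:** the target SMILES has no stereocentre (coelenterazine is achiral, drawn as the 7H‑imidazo[1,2‑a]pyrazin‑3‑one tautomer), so there is no enantiomer to control. The L‑amino acids are used only because they are the cheapest forms; their stereocentres end up as sp2 carbons.

## Retrosynthetic overview

1. Coelenterazine 10 ⇒ pyrazinone 4 + L‑tyrosine 5, disconnecting C8a–N1 and C3(=O)–N4 (dehydrative [3+2] annulation; imidazolone ring formed last).
2. Pyrazinone 4 ⇒ 4‑hydroxyphenylglyoxal 2 + L‑phenylalaninamide 3, disconnecting two ring C–N bonds (Jones condensation; pyrazine ring formed first).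
3. Glyoxal 2 ⇒ 4'‑hydroxyacetophenone 1 (C–H oxidation).
4. No protecting group is isolated: the three OH groups are masked and released as TMS ethers within the last step.

## Route

**Step 1**
Reactants: 1 4'‑hydroxyacetophenone
Product: 2 4‑hydroxyphenylglyoxal monohydrate
Conditions: SeO2 (1.1 equiv), 1,4‑dioxane/H2O (20:1), reflux, 6 h; filter off Se; crystallise from water
Reagents that add atoms: selenium dioxide O=[Se]=O; water O
Why: Riley oxidation of the enolisable aryl methyl ketone (ene reaction/[2,3]‑shift) gives the α‑ketoaldehyde, which crystallises as its gem‑diol; the free para‑phenol is tolerated and no stereocentre is involved.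

**Step 2**
Reactants: 2 4‑hydroxyphenylglyoxal monohydrate; 3 L‑phenylalaninamide hydrochloride
Product: 4 3‑benzyl‑5‑(4‑hydroxyphenyl)pyrazin‑2(1H)‑one
Conditions: NaOH (aq, 3.5 equiv, slow addition), MeOH, −35 °C → rt, 3 h; then aq HCl to pH 5, filter
Reagents that add atoms: none
Why: Jones 2‑hydroxypyrazine synthesis, a base‑mediated double condensation of an α‑aminoamide with an α‑ketoaldehyde (two C–N bonds) that favours the 3,5‑disubstituted isomer with aryl glyoxals; tautomerisation aromatises the ring and turns the phenylalanine stereocentre into sp2 C3.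

**Step 3**
Reactants: 4 3‑benzyl‑5‑(4‑hydroxyphenyl)pyrazin‑2(1H)‑one; 5 L‑tyrosine (2.0 equiv)
Product: 10 coelenterazine, via bis‑TMS pyrazine 6 (not isolated), via tris‑TMS tyrosine 7 (not isolated), via silylated N‑pyrazinyl tyrosine ester 8 (not isolated), via tris‑TMS coelenterazine 9 (not isolated)
Conditions: HMDS (10 equiv, neat), TMSOTf (0.3 equiv), sealed tube, Ar, 145 °C, 24–36 h; evaporate; then 1.25 M HCl in degassed MeOH, 0 °C → rt, Ar
Reagents that add atoms: none
Why: Proposed new method: a silylative deoxyaminative [3+2] annulation of a pyrazin‑2(1H)‑one with a free α‑amino acid — HMDS persilylates both partners (6 and 7), which masks all OH groups and dissolves tyrosine; the TMSOTf‑activated 2‑silyloxypyrazine 6 undergoes addition–elimination by the amine of 7 with loss of (Me3Si)2O to forge C8a–N1 (8); the amidine‑type ring nitrogen of 8 then attacks the TMSOTf‑activated silyl ester (5‑exo) to forge C3–N4, and the imidazolone is trapped by O‑silylation as the aromatic 3‑silyloxyimidazo[1,2‑a]pyrazine 9, which together with Si–O–Si formation drives both dehydrations (acylation of the pyrazinone nitrogen before amination would funnel to the same 9); acidic methanolysis under argon then releases 10, whose C2 is sp2, so the tyrosine configuration is irrelevant; closest known reaction types are the silylation–amination of hydroxy‑N‑heterocycles (Vorbrüggen), HMDS‑mediated lactamisation of amino acids through silyl esters, and the Ac2O cyclisation of N‑(pyrazin‑2‑yl)‑α‑amino acids to 3‑acyloxyimidazo[1,2‑a]pyrazines.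

## Compound list

1 | 4'‑hydroxyacetophenone [1‑(4‑hydroxyphenyl)ethan‑1‑one] | CC(=O)c1ccc(O)cc1 | starting material
2 | 4‑hydroxyphenylglyoxal monohydrate [2,2‑dihydroxy‑1‑(4‑hydroxyphenyl)ethan‑1‑one] | OC(O)C(=O)c1ccc(O)cc1 | intermediate
3 | L‑phenylalaninamide hydrochloride [(2S)‑2‑amino‑3‑phenylpropanamide hydrochloride] | Cl.N[C@@H](Cc1ccccc1)C(N)=O | starting material
4 | 3‑benzyl‑5‑(4‑hydroxyphenyl)pyrazin‑2(1H)‑one | O=c1[nH]cc(-c2ccc(O)cc2)nc1Cc1ccccc1 | intermediate
5 | L‑tyrosine [(2S)‑2‑amino‑3‑(4‑hydroxyphenyl)propanoic acid] | N[C@@H](Cc1ccc(O)cc1)C(=O)O | starting material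
6 | 3‑benzyl‑2‑(trimethylsilyloxy)‑5‑[4‑(trimethylsilyloxy)phenyl]pyrazine | C[Si](C)(C)Oc1ccc(cc1)-c1cnc(O[Si](C)(C)C)c(Cc2ccccc2)n1 | intermediate (not isolated)
7 | N,O,O'‑tris(trimethylsilyl)‑L‑tyrosine | C[Si](C)(C)N[C@@H](Cc1ccc(O[Si](C)(C)C)cc1)C(=O)O[Si](C)(C)C | intermediate (not isolated)
8 | trimethylsilyl N‑{3‑benzyl‑5‑[4‑(trimethylsilyloxy)phenyl]pyrazin‑2‑yl}‑O‑(trimethylsilyl)‑L‑tyrosinate (2S drawn; any erosion is inconsequential) | C[Si](C)(C)OC(=O)[C@H](Cc1ccc(O[Si](C)(C)C)cc1)Nc1ncc(-c2ccc(O[Si](C)(C)C)cc2)nc1Cc1ccccc1 | intermediate (not isolated)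
9 | 8‑benzyl‑3‑(trimethylsilyloxy)‑2‑[4‑(trimethylsilyloxy)benzyl]‑6‑[4‑(trimethylsilyloxy)phenyl]imidazo[1,2‑a]pyrazine | C[Si](C)(C)Oc1ccc(Cc2nc3c(Cc4ccccc4)nc(-c4ccc(O[Si](C)(C)C)cc4)cn3c2O[Si](C)(C)C)cc1 | intermediate (not isolated)
10 | coelenterazine [8‑benzyl‑2‑(4‑hydroxybenzyl)‑6‑(4‑hydroxyphenyl)imidazo[1,2‑a]pyrazin‑3(7H)‑one] | O=c1c(Cc2ccc(O)cc2)nc2c(Cc3ccccc3)[nH]c(-c3ccc(O)cc3)cn1-2 | target

## Summary

Total step count: 3. Longest linear sequence: 3 steps (1 → 2 → 4 → 10).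

**Steps most likely to fail**

**Step 3 (the proposed annulation).** The silyloxypyrazine may be too weak an electrophile for the hindered silylated amino acid, or tyrosine may self‑condense. The fallback uses known chemistry, sets out from 4 and comes back at 10. The phenol of 4 is silylated (TBSCl, imidazole, DMF; aqueous work‑up) to give 3‑benzyl‑5‑[4‑(tert‑butyldimethylsilyloxy)phenyl]pyrazin‑2(1H)‑one F1. Tf2O/pyridine in CH2Cl2 at 0 °C gives 3‑benzyl‑5‑[4‑(tert‑butyldimethylsilyloxy)phenyl]pyrazin‑2‑yl trifluoromethanesulfonate F2. Buchwald–Hartwig N‑arylation of commercial O‑tert‑butyl‑L‑tyrosine methyl ester hydrochloride (Pd(OAc)2, rac‑BINAP, Cs2CO3, toluene, 80 °C) gives methyl N‑{3‑benzyl‑5‑[4‑(tert‑butyldimethylsilyloxy)phenyl]pyrazin‑2‑yl}‑O‑tert‑butyl‑L‑tyrosinate F3. 6 M aq HCl/dioxane at 70 °C hydrolyses the ester and cleaves both ethers to give N‑[3‑benzyl‑5‑(4‑hydroxyphenyl)pyrazin‑2‑yl]‑L‑tyrosine F4. Carbodiimide cyclodehydration (DCC, CH2Cl2/DMF, Ar, 0 °C → rt) then closes the imidazolone to 10.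

**Step 2 (Jones condensation with a free para‑phenol).** The phenoxide deactivates the aryl ketone, so low conversion or a 3,5/3,6 isomer mixture is possible. The fallback sets out from 3 and comes back at 4. Jones condensation of 3 with aqueous glyoxal (NaOH, MeOH, −30 °C → rt) gives 3‑benzylpyrazin‑2(1H)‑one F5, with no regiochemical question. NBS in DMF at 0 °C brominates para to the lactam oxygen to give 3‑benzyl‑5‑bromopyrazin‑2(1H)‑one F6. Suzuki–Miyaura coupling with 4‑hydroxyphenylboronic acid (Pd(dppf)Cl2, Na2CO3, dioxane/H2O, 90 °C) installs the aryl group and gives 4.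

**Step 1 (SeO2 oxidation).** Over‑oxidation to the arylglyoxylic acid and selenium contamination are the risks. The fallback sets out from 1 and comes back at 2. α‑Bromination (CuBr2, EtOAc/CHCl3, reflux) gives 2‑bromo‑1‑(4‑hydroxyphenyl)ethan‑1‑one F7. Kornblum oxidation (DMSO, rt → 50 °C, then pouring into water) gives 2.

## Further compounds

F1 | step 3 | 3‑benzyl‑5‑[4‑(tert‑butyldimethylsilyloxy)phenyl]pyrazin‑2(1H)‑one | O=c1[nH]cc(-c2ccc(O[Si](C)(C)C(C)(C)C)cc2)nc1Cc1ccccc1
F2 | step 3 | 3‑benzyl‑5‑[4‑(tert‑butyldimethylsilyloxy)phenyl]pyrazin‑2‑yl trifluoromethanesulfonate | FC(F)(F)S(=O)(=O)Oc1ncc(-c2ccc(O[Si](C)(C)C(C)(C)C)cc2)nc1Cc1ccccc1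
F3 | step 3 | methyl N‑{3‑benzyl‑5‑[4‑(tert‑butyldimethylsilyloxy)phenyl]pyrazin‑2‑yl}‑O‑tert‑butyl‑L‑tyrosinate | COC(=O)[C@H](Cc1ccc(OC(C)(C)C)cc1)Nc1ncc(-c2ccc(O[Si](C)(C)C(C)(C)C)cc2)nc1Cc1ccccc1
F4 | step 3 | N‑[3‑benzyl‑5‑(4‑hydroxyphenyl)pyrazin‑2‑yl]‑L‑tyrosine | OC(=O)[C@H](Cc1ccc(O)cc1)Nc1ncc(-c2ccc(O)cc2)nc1Cc1ccccc1
F5 | step 2 | 3‑benzylpyrazin‑2(1H)‑one | O=c1[nH]ccnc1Cc1ccccc1
F6 | step 2 | 3‑benzyl‑5‑bromopyrazin‑2(1H)‑one | O=c1[nH]cc(Br)nc1Cc1ccccc1
F7 | step 1 | 2‑bromo‑1‑(4‑hydroxyphenyl)ethan‑1‑one | O=C(CBr)c1ccc(O)cc1
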